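## The problem

Atom numbering used throughout: O1, C2 (lactone C=O), C3 (methyl-bearing), C4 (enol OH), C5, then the chain C6–C14, ring A (C15 bearing the chain, C16 the α-CH, C17 bearing the methylene C19, C18 the β-CH), and ring B (C20–C23).

Target 32 is an open-chain C25 compound with three separate rings: a 3-methyltetronic acid, a 2,4-disubstituted furan (ring A) and a 3-substituted furan (ring B), the two furans being joined only through C19. The rings are linked by the chain C6–C14, so the task is chain assembly with control of three double bonds: the Z ylidene C5=C6 and the 9E,11E diene whose C11 carries a methyl group. C7 (S) is the only stereocentre and is isolated, so it can neither steer nor be steered by another element. It has to come from an auxiliary and then be protected from epimerisation while C6 is an aldehyde and, later, while C7–H is the γ-position of the ylidene lactone. Both furans, the doubly activated methylene C19 and the diene do not tolerate strong acid, electrophilic oxidants or radical conditions, and the acidic tetronic acid is best carried as its methyl ether to the last step. Ring A is the real difficulty, because substitution or metalation of a 3-alkylfuran goes mainly to the position next to the substituent and does not give the 2,4-pattern. That pattern is what a ketone and a terminal alkyne give when joined through the ketone α-carbon: C17 with its oxygen and C19 is the ketone, C18 its α-carbon, C15 the substituted and C16 the unsubstituted alkyne carbon. A formal (3+2) annulation of a keto-stabilised sulfonium ylide with a 4-pentynyl ether is therefore the central step.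

## Retrosynthesis

**Unmasking and C5=C6.** The last operation is O-demethylation of methyl ether 31 to 32. The C5=C6 bond of 31 is traced back to aldol adduct 29 (through mesylate 30), and the C5–C6 bond of 29 is cut to the C5 anion of methyl tetronate 28 and aldehyde 24. This is preferred to closing the tetronic acid ring last, which would need a C5 α-hydroxy ester and a base-mediated ring closure next to C7. The chosen cut removes a complete achiral heterocycle, and the Z geometry is the thermodynamic outcome of an E1cB elimination. 28 goes back by O-methylation to 27 and by bromination–lactonisation (through 26) to keto ester 25. The forward steps must add at low temperature without epimerising C7 of 24 and must eliminate without removing the γ-proton at C7.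

**C9=C10.** Aldehyde 24 comes from alcohol 23 and its silyl ether 22. The disubstituted E alkene C9=C10 of 22 is cut to the C6–C9 tetrazolyl sulfone 21 and the C10–C23 enal 13. The neighbouring cuts are worse: C11=C12 is trisubstituted and an olefination onto a methyl ketone would not control its geometry, and C10–C11 would need two stereodefined alkenyl partners. The chosen cut separates the small chiral piece from the achiral furan piece. It asks only for E selectivity, the normal result when an unbranched alkyl sulfone of this type meets an enal.

**The chiral sulfone.** 21 goes back to sulfide 20 and alcohol 19 (C9–S bond). The C9 oxygen of 19 comes from oxidative cleavage of the terminal alkene of 17 (through ozonide 18), and 17 from alcohol 16 and imide 15. The C7–C8 bond of 15 is cut to the propionyl imide 14. An auxiliary-controlled allylation sets C7; the allyl group reacts cleanly with the imide enolate and carries C8 and C9. The (R)-benzyl auxiliary leads to the (S) centre.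

**C11=C12.** Enal 13 is cut at its trisubstituted alkene into aldehyde 11 and the stabilised phosphorane 12, which supplies C10, C11 and the C11 methyl in one piece and should give the E enal. 11 comes from alcohol 10 and silyl ether 9.

**Ring A.** In 9 the bonds C15–C18 and O–C16 are cut, giving ylide 6 and alkyne 8. Cuts outside the ring (C17–C19 or C14–C15) would need a furan already carrying two different handles in the 2,4-relationship, which only moves the problem. The cut inside the ring creates the pattern from the connectivity of a ketone and a terminal alkyne, with ring B and C19 already in place. The forward reaction must bond the ylide carbon to the internal alkyne carbon only, close through oxygen faster than the carbene intermediate attacks ring B, and leave the silyl ether and both furans alone.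

**Ylide and alkyne.** 6 arises by deprotonation of sulfonium salt 5, 5 by S-alkylation with bromo ketone 4, and 4 by one-carbon homologation of acid 1 (through 2 and 3). Alkyne 8 is the silyl ether of 7.

## Roads not taken

**Alternative 1:** The cut is at C10–C11 and at the C11–methyl bond, with C11–C14 and the C14 oxygen coming from 2,3-dihydrofuran A3.
- Forward key step: the 5-lithio derivative of A3 and the alkenyllithium from the E-alkenyl iodide A2 are combined on copper (CuBr·SMe2). The alkenyl group migrates to the metalated ring carbon with expulsion of the ring oxygen (1,2-metallate shift), and the resulting alkenylcopper is methylated with MeI to give dienol A1 (C6–C14).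
- Merits: both diene geometries come from stereospecific events (retention in A2, inversion in the shift), the C11 methyl and a C14 hydroxyl handle appear in the same flask, and the assembly is convergent.
- Weak points: ring A and the difurylmethane unit remain unmade. A1 would still have to be joined at C14 to a 4-metalated 2-(furan-3-ylmethyl)furan, a species that direct metalation does not provide. The step also needs t-BuLi, stoichiometric copper and either a second equivalent of A2 or a dummy ligand.
- Comparison: this road controls the trisubstituted alkene better than the Wittig/Julia–Kocienski pair, which is selective but not stereospecific. Against that, the chosen plan solves ring A outright and builds the diene with two olefinations of well-established E preference from cheap reagents.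

**Alternative 2:** The cut is at O1–C2, undoing a ring expansion of the 4-hydroxycyclobutenone A5, itself the adduct of a C6 organometallic with cyclobutenedione A6.
- Forward key step: Pb(OAc)4 converts the tertiary alcohol of A5 into an alkoxy radical, the strained ring bond breaks, the acyl radical is oxidised to an acylium ion, the new ketone oxygen captures it, and loss of a C6 proton gives the ylidene A4, which is the same compound as 31.
- Merits: it avoids the α-chiral aldehyde 24 and the base-mediated aldol–elimination, so C7 is never next to an enolisable carbonyl, and the tetronate substitution pattern is inherited from A6.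
- Weak points: an oxidant of this type with radical and cationic intermediates meets two furans (prone to 2,5-acetoxylation), the C19 methylene and a diene; the cation at C5 sits four atoms from C9=C10 and could cyclise onto it. The Z/E outcome of the proton loss is not secured. A C6 organometallic carrying the whole chain must be made from 23 in extra steps, and A6 needs its own preparation.
- Comparison: the endgame is identical (demethylation of 31). This road protects C7 better. The chosen plan sets against it non-oxidising, low-temperature chemistry and a thermodynamically controlled Z elimination.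

**Alternative 3:** The cut is at C17–C18 and O–C17 of ring A.
- Forward key step: Sonogashira coupling (PdCl2(PPh3)2/CuI) of the Z-iodoallylic alcohol A9 with 3-ethynylfuran A8 gives a Z-enynol. Its hydroxyl adds 5-exo-dig to the alkyne, and the exocyclic enol ether tautomerises to the furan A7, creating C19 as a methylene.
- Merits: the 2,4-pattern follows from connectivity alone, with no regiochemical question. Cycloisomerisation of Z-enynols is tolerant of alkyl substituents and is arguably better founded than extending the gold annulation to an alkyl ketone ylide. The C11–C12 alkyne of A7 could give the trisubstituted alkene by syn-hydrometalation and coupling.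
- Weak points: A9 requires a carbomagnesiation–iodination sequence with an excess of a functionalised Grignard reagent, and A8 is volatile and prone to polymerise. The ring closure may stall at the exocyclic dihydrofuran or go 6-endo. Hydrometalation of A7 must distinguish C11 from C12, whose substituents (methyl and a primary alkyl) differ little.
- Comparison: for ring A this road is at least as secure. The chosen plan sets against it two partners made in a few steps from commercial 1 and 7, a C12 oxygen handle that reaches aldehyde 11 in two steps, and a diene synthesis that does not depend on the regiochemistry of an almost symmetrical alkyne.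

Key step: step 5

## Route

Remark 1: enolates, the sulfonyl carbanion and the organogold species of the catalytic cycle are treated as transient and carry no number.
Remark 2: ozonide 18, aldol adduct 29 and mesylate 30 form as diastereomer mixtures at centres that the next operation destroys; their SMILES leave those centres open.

Step 1
Reactants: 1 furan-3-ylacetic acid
Product: 4 1-bromo-3-(furan-3-yl)propan-2-one, via mixed carbonic anhydride 2 (not isolated), via diazo ketone 3 (not isolated)
Conditions: ClCO2Et, Et3N, THF, −15 °C; CH2N2, Et2O, 0 °C; then 48% aq. HBr, 0 °C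
Reagents that add atoms: diazomethane, C=[N+]=[N-]; hydrogen bromide, Br; ethyl chloroformate, CCOC(=O)Cl (its atoms stay only in 2)
Why: Mixed-anhydride activation, acylation of diazomethane (first stage of an Arndt–Eistert sequence) and hydrobromination of the diazo ketone in the same flask, bromide displacing N2 from the protonated diazo carbon; no acid chloride is made and contact with HBr is brief and cold, which should spare ring B.

Step 2
Reactants: 4 1-bromo-3-(furan-3-yl)propan-2-one
Product: 5 [3-(furan-3-yl)-2-oxopropyl]dimethylsulfonium bromide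
Conditions: Me2S (excess), acetone, rt, dark
Reagents that add atoms: dimethyl sulfide, CSC
Why: SN2 S-alkylation of the sulfide by the activated α-bromo ketone; the salt should crystallise from acetone, leaving neutral impurities behind.

Step 3
Reactants: 5 [3-(furan-3-yl)-2-oxopropyl]dimethylsulfonium bromide
Product: 6 dimethylsulfonium 3-(furan-3-yl)-2-oxopropylide
Conditions: aq. NaOH, CH2Cl2, 0 °C; extracted, dried and used at once
Reagents that add atoms: none
Why: Deprotonation between S+ and C=O, by far the most acidic C–H (well above the furyl CH2), is the standard preparation of keto-stabilised sulfonium ylides; immediate use allows for the limited shelf life of alkyl ketone ylides.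

Step 4
Reactants: 7 pent-4-yn-1-ol
Product: 8 tert-butyldimethyl(pent-4-yn-1-yloxy)silane
Conditions: TBSCl, imidazole, CH2Cl2, 0 °C → rt
Reagents that add atoms: tert-butyldimethylsilyl chloride, CC(C)(C)[Si](C)(C)Cl
Why: Standard silylation of a primary alcohol; it removes the hydroxyl that would otherwise add to the gold-activated alkyne in step 5.

Step 5
Reactants: 6 dimethylsulfonium 3-(furan-3-yl)-2-oxopropylide; 8 tert-butyldimethyl(pent-4-yn-1-yloxy)silane
Product: 9 tert-butyl{3-[5-(furan-3-ylmethyl)furan-3-yl]propoxy}dimethylsilane
Conditions: Ph3PAuNTf2 (5 mol %), 8 (2 equiv), ClCH2CH2Cl, 60 °C, slow addition of 6, argon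
Reagents that add atoms: none
Why: Formal (3+2) ylide–alkyne annulation under catalysis by monovalent gold: the cationic gold π-complex of 8 is attacked by the ylide carbon C18 at the internal carbon C15 (bond C15–C18), giving a vinylgold that still carries the sulfonium group. Electron release from the C16–Au bond expels Me2S and leaves an α,β-unsaturated gold carbene at C16 with the ketone oxygen 1,5 to it; attack of that oxygen on C16 (bond O–C16) closes ring A in a five-membered O-cyclisation of the cis keto vinylcarbene, the C16–Au bond lying outside the ring, and loss of the gold fragment gives the aromatic furan. The closest known reaction type is the gold-catalysed annulation of carbonyl-stabilised sulfonium ylides with terminal alkynes to 2,4-disubstituted furans, documented mainly for aryl ketone ylides; 6 is an alkyl ketone member of the same class. No stereocentre is formed. Regioselectivity is needed and is secured by the terminal alkyl alkyne, whose π-complex is polarised toward the substituted carbon (attack at C16 would give the 2,5-isomer). Chemoselectivity is needed as well and rests on the five-membered oxygen capture outrunning attack of the carbene on ring B, which would require a seven-membered closure. The silyl ether and the furans are weak ligands for the soft cation, and slow addition of 6 to excess 8 keeps the ylide concentration low, limiting ylide–carbene coupling and catalyst sequestration.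

Step 6
Reactants: 9 tert-butyl{3-[5-(furan-3-ylmethyl)furan-3-yl]propoxy}dimethylsilane
Product: 10 3-[5-(furan-3-ylmethyl)furan-3-yl]propan-1-ol
Conditions: Bu4NF, THF, 0 °C → rt
Reagents that add atoms: none
Why: Fluoride-induced cleavage of the Si–O bond under neutral conditions, which both furans tolerate.

Step 7
Reactants: 10 3-[5-(furan-3-ylmethyl)furan-3-yl]propan-1-ol
Product: 11 3-[5-(furan-3-ylmethyl)furan-3-yl]propanal
Conditions: Dess–Martin periodinane, NaHCO3, CH2Cl2, 0 °C → rt
Reagents that add atoms: none
Why: Dess–Martin oxidation stops at the aldehyde and does not attack furans; the bicarbonate buffer neutralises the acetic acid released.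

Step 8
Reactants: 11 3-[5-(furan-3-ylmethyl)furan-3-yl]propanal; 12 2-(triphenylphosphoranylidene)propanal
Product: 13 (2E)-5-[5-(furan-3-ylmethyl)furan-3-yl]-2-methylpent-2-enal
Conditions: toluene, 90 °C
Reagents that add atoms: none
Why: Wittig olefination with a stabilised ylide, which should give the E trisubstituted enal and react only once because enal 13 is far less electrophilic than 11.

Step 9
Reactants: 14 (4R)-4-benzyl-3-propanoyl-1,3-oxazolidin-2-one
Product: 15 (4R)-4-benzyl-3-[(2S)-2-methylpent-4-enoyl]-1,3-oxazolidin-2-one
Conditions: NaN(SiMe3)2, THF, −78 °C; allyl iodide, −78 → −45 °C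
Reagents that add atoms: allyl iodide, C=CCI
Why: Evans alkylation: the chelated Z sodium enolate is allylated on the face opposite the benzyl group, which for the (R)-auxiliary gives the (2S) acyl unit, the future C7.

Step 10
Reactants: 15 (4R)-4-benzyl-3-[(2S)-2-methylpent-4-enoyl]-1,3-oxazolidin-2-one
Product: 16 (2S)-2-methylpent-4-en-1-ol
Conditions: LiBH4, MeOH (1 equiv), Et2O, 0 °C
Reagents that add atoms: none
Why: Reductive removal of the auxiliary by selective hydride attack on the exocyclic imide carbonyl, without enolisation of C7; the volatile alcohol is kept in solution and carried on.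

Step 11
Reactants: 16 (2S)-2-methylpent-4-en-1-ol
Product: 17 tert-butyl{[(2S)-2-methylpent-4-en-1-yl]oxy}diphenylsilane
Conditions: TBDPSCl, imidazole, DMF, rt
Reagents that add atoms: tert-butyldiphenylsilyl chloride, CC(C)(C)[Si](Cl)(c1ccccc1)c1ccccc1
Why: Standard silylation; the TBDPS ether should survive ozone, peroxide and KN(SiMe3)2 and makes the small fragment non-volatile.

Step 12
Reactants: 17 tert-butyl{[(2S)-2-methylpent-4-en-1-yl]oxy}diphenylsilane
Product: 19 (3S)-4-[(tert-butyldiphenylsilyl)oxy]-3-methylbutan-1-ol, via ozonide 18 (not isolated)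
Conditions: O3, CH2Cl2, −78 °C; then NaBH4, MeOH, −78 °C → rt
Reagents that add atoms: ozone, [O-][O+]=O
Why: Ozonolysis with hydride work-up turns the terminal alkene into the C9 primary alcohol in one flask; no other oxidisable group is present.

Step 13
Reactants: 19 (3S)-4-[(tert-butyldiphenylsilyl)oxy]-3-methylbutan-1-ol
Product: 20 5-({(3S)-4-[(tert-butyldiphenylsilyl)oxy]-3-methylbutyl}sulfanyl)-1-phenyl-1H-tetrazole
Conditions: 1-phenyl-1H-tetrazole-5-thiol, PPh3, DIAD, THF, 0 °C → rt
Reagents that add atoms: 1-phenyl-1H-tetrazole-5-thiol, Sc1nnnn1-c1ccccc1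
Why: Mitsunobu thioetherification of an unhindered primary alcohol with an acidic heteroaryl thiol.

Step 14
Reactants: 20 5-({(3S)-4-[(tert-butyldiphenylsilyl)oxy]-3-methylbutyl}sulfanyl)-1-phenyl-1H-tetrazole
Product: 21 5-({(3S)-4-[(tert-butyldiphenylsilyl)oxy]-3-methylbutyl}sulfonyl)-1-phenyl-1H-tetrazole
Conditions: (NH4)6Mo7O24·4H2O (10 mol %), 30% H2O2, EtOH, 0 °C → rt
Reagents that add atoms: hydrogen peroxide, OO
Why: Molybdate-catalysed peroxide oxidation of sulfide to sulfone; the silyl ether and the saturated chain are inert.

Step 15
Reactants: 21 5-({(3S)-4-[(tert-butyldiphenylsilyl)oxy]-3-methylbutyl}sulfonyl)-1-phenyl-1H-tetrazole; 13 (2E)-5-[5-(furan-3-ylmethyl)furan-3-yl]-2-methylpent-2-enal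
Product: 22 tert-butyl{[(2S,4E,6E)-9-[5-(furan-3-ylmethyl)furan-3-yl]-2,6-dimethylnona-4,6-dien-1-yl]oxy}diphenylsilane
Conditions: KN(SiMe3)2, DME, −60 °C; then 13, −60 °C → rt
Reagents that add atoms: none
Why: Julia–Kocienski olefination: the potassium sulfonyl carbanion adds to the enal and Smiles rearrangement with loss of SO2 and the tetrazolone forms C9=C10; an unbranched alkyl sulfone, a conjugated aldehyde and K+ in DME should favour the E alkene. C11=C12 and C7 (γ to sulfur, not acidic) are not touched.

Step 16
Reactants: 22 tert-butyl{[(2S,4E,6E)-9-[5-(furan-3-ylmethyl)furan-3-yl]-2,6-dimethylnona-4,6-dien-1-yl]oxy}diphenylsilane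
Product: 23 (2S,4E,6E)-9-[5-(furan-3-ylmethyl)furan-3-yl]-2,6-dimethylnona-4,6-dien-1-ol
Conditions: Bu4NF, THF, rt
Reagents that add atoms: none
Why: Fluoride desilylation under neutral conditions that leave diene and furans alone.

Step 17
Reactants: 23 (2S,4E,6E)-9-[5-(furan-3-ylmethyl)furan-3-yl]-2,6-dimethylnona-4,6-dien-1-ol
Product: 24 (2S,4E,6E)-9-[5-(furan-3-ylmethyl)furan-3-yl]-2,6-dimethylnona-4,6-dienal
Conditions: Dess–Martin periodinane, NaHCO3, CH2Cl2, 0 °C; used crude
Reagents that add atoms: none
Why: Buffered Dess–Martin oxidation is non-basic, and immediate use of the crude aldehyde protects the α-stereocentre C7.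

Step 18
Reactants: 25 ethyl 2-methyl-3-oxobutanoate
Product: 27 4-hydroxy-3-methylfuran-2(5H)-one, via ethyl 4-bromo-2-methyl-3-oxobutanoate 26 (not isolated)
Conditions: Br2, CHCl3, 0 °C → rt; evaporate; neat, 110 °C
Reagents that add atoms: bromine, BrBr (its atom stays only in 26)
Why: Bromination of the β-keto ester ends, after HBr-mediated equilibration, at the terminal C4 position; on heating the ester oxygen displaces bromide with loss of bromoethane (lactonisation) to give the tetronic acid.

Step 19
Reactants: 27 4-hydroxy-3-methylfuran-2(5H)-one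
Product: 28 4-methoxy-3-methylfuran-2(5H)-one
Conditions: Me2SO4, K2CO3, acetone, reflux
Reagents that add atoms: dimethyl sulfate, COS(=O)(=O)OC
Why: O-Alkylation of the vinylogous acid with a hard methylating agent gives the 4-methoxy butenolide and masks the acidic enol for the base chemistry to come.

Step 20
Reactants: 28 4-methoxy-3-methylfuran-2(5H)-one; 24 (2S,4E,6E)-9-[5-(furan-3-ylmethyl)furan-3-yl]-2,6-dimethylnona-4,6-dienal
Product: 29 5-{(2S,4E,6E)-9-[5-(furan-3-ylmethyl)furan-3-yl]-1-hydroxy-2,6-dimethylnona-4,6-dien-1-yl}-4-methoxy-3-methylfuran-2(5H)-one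
Conditions: LiN(i-Pr)2, THF, −78 °C; then 24, −78 °C; AcOH quench at −78 °C
Reagents that add atoms: none
Why: Directed aldol addition: deprotonation of 28 at C5 gives an aromatic 2-furanolate that adds to the aldehyde at low temperature, where enolisation of 24 should not compete. The two new centres (C5, C6) form as a mixture that step 21 removes.

Step 21
Reactants: 29 aldol adduct (name as in step 20)
Product: 31 (5Z)-5-{(2S,4E,6E)-9-[5-(furan-3-ylmethyl)furan-3-yl]-2,6-dimethylnona-4,6-dien-1-ylidene}-4-methoxy-3-methylfuran-2(5H)-one, via mesylate 30 (not isolated)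
Conditions: MsCl, Et3N, CH2Cl2, 0 °C; then DBU, 0 °C → rt
Reagents that add atoms: methanesulfonyl chloride, CS(=O)(=O)Cl (its atoms stay only in 30)
Why: Mesylation and E1cB elimination through the C5 carbanion; the Z ylidene is favoured because in the E isomer the C7 substituent would clash with the C4 methoxy group. DBU should be too weak to remove the vinylogous γ-proton at C7.

Step 22
Reactants: 31 (5Z)-ylidene methyl ether (name as in step 21)
Product: 32 (5Z)-5-{(2S,4E,6E)-9-[5-(furan-3-ylmethyl)furan-3-yl]-2,6-dimethylnona-4,6-dien-1-ylidene}-4-hydroxy-3-methylfuran-2(5H)-one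
Conditions: n-PrSLi (from n-PrSH, n-BuLi), HMPA, rt; then cold dilute HCl to pH 3
Reagents that add atoms: none
Why: SN2 demethylation of the vinylogous methyl ester by a soft thiolate in a dipolar aprotic solvent, the tetronate anion being the leaving group; the non-acidic, non-oxidising conditions should spare furans, diene and C7, and brief mild acidification frees the tetronic acid.

## Compound list

1 | furan-3-ylacetic acid | OC(=O)Cc1ccoc1 | starting material
2 | ethyl carbonic 2-(furan-3-yl)acetic anhydride | CCOC(=O)OC(=O)Cc1ccoc1 | intermediate (not isolated)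
3 | 1-diazo-3-(furan-3-yl)propan-2-one | [N-]=[N+]=CC(=O)Cc1ccoc1 | intermediate (not isolated)
4 | 1-bromo-3-(furan-3-yl)propan-2-one | BrCC(=O)Cc1ccoc1 | intermediate
5 | [3-(furan-3-yl)-2-oxopropyl]dimethylsulfonium bromide | C[S+](C)CC(=O)Cc1ccoc1.[Br-] | intermediate
6 | dimethylsulfonium 3-(furan-3-yl)-2-oxopropylide | C[S+](C)[CH-]C(=O)Cc1ccoc1 | intermediate
7 | pent-4-yn-1-ol | C#CCCCO | starting material
8 | tert-butyldimethyl(pent-4-yn-1-yloxy)silane | C#CCCCO[Si](C)(C)C(C)(C)C | intermediate
9 | tert-butyl{3-[5-(furan-3-ylmethyl)furan-3-yl]propoxy}dimethylsilane | CC(C)(C)[Si](C)(C)OCCCc1coc(Cc2ccoc2)c1 | intermediate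
10 | 3-[5-(furan-3-ylmethyl)furan-3-yl]propan-1-ol | OCCCc1coc(Cc2ccoc2)c1 | intermediate
11 | 3-[5-(furan-3-ylmethyl)furan-3-yl]propanal | O=CCCc1coc(Cc2ccoc2)c1 | intermediate
12 | 2-(triphenylphosphoranylidene)propanal | CC(C=O)=P(c1ccccc1)(c1ccccc1)c1ccccc1 | starting material
13 | (2E)-5-[5-(furan-3-ylmethyl)furan-3-yl]-2-methylpent-2-enal | O=C/C(C)=C/CCc1coc(Cc2ccoc2)c1 | intermediate
14 | (4R)-4-benzyl-3-propanoyl-1,3-oxazolidin-2-one | CCC(=O)N1[C@H](Cc2ccccc2)COC1=O | starting material
15 | (4R)-4-benzyl-3-[(2S)-2-methylpent-4-enoyl]-1,3-oxazolidin-2-one | C=CC[C@H](C)C(=O)N1[C@H](Cc2ccccc2)COC1=O | intermediate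
16 | (2S)-2-methylpent-4-en-1-ol | C=CC[C@H](C)CO | intermediate
17 | tert-butyl{[(2S)-2-methylpent-4-en-1-yl]oxy}diphenylsilane | C=CC[C@H](C)CO[Si](c1ccccc1)(c1ccccc1)C(C)(C)C | intermediate
18 | 3-{(2S)-3-[(tert-butyldiphenylsilyl)oxy]-2-methylpropyl}-1,2,4-trioxolane (mixture at the ring carbon) | CC(C)(C)[Si](c1ccccc1)(c1ccccc1)OC[C@@H](C)CC1OCOO1 | intermediate (not isolated)
19 | (3S)-4-[(tert-butyldiphenylsilyl)oxy]-3-methylbutan-1-ol | CC(C)(C)[Si](c1ccccc1)(c1ccccc1)OC[C@@H](C)CCO | intermediate
20 | 5-({(3S)-4-[(tert-butyldiphenylsilyl)oxy]-3-methylbutyl}sulfanyl)-1-phenyl-1H-tetrazole | CC(C)(C)[Si](c1ccccc1)(c1ccccc1)OC[C@@H](C)CCSc1nnnn1-c1ccccc1 | intermediate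
21 | 5-({(3S)-4-[(tert-butyldiphenylsilyl)oxy]-3-methylbutyl}sulfonyl)-1-phenyl-1H-tetrazole | CC(C)(C)[Si](c1ccccc1)(c1ccccc1)OC[C@@H](C)CCS(=O)(=O)c1nnnn1-c1ccccc1 | intermediate
22 | tert-butyl{[(2S,4E,6E)-9-[5-(furan-3-ylmethyl)furan-3-yl]-2,6-dimethylnona-4,6-dien-1-yl]oxy}diphenylsilane | CC(C)(C)[Si](c1ccccc1)(c1ccccc1)OC[C@@H](C)C/C=C/C(C)=C/CCc1coc(Cc2ccoc2)c1 | intermediate
23 | (2S,4E,6E)-9-[5-(furan-3-ylmethyl)furan-3-yl]-2,6-dimethylnona-4,6-dien-1-ol | OC[C@@H](C)C/C=C/C(C)=C/CCc1coc(Cc2ccoc2)c1 | intermediate
24 | (2S,4E,6E)-9-[5-(furan-3-ylmethyl)furan-3-yl]-2,6-dimethylnona-4,6-dienal | O=C[C@@H](C)C/C=C/C(C)=C/CCc1coc(Cc2ccoc2)c1 | intermediate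
25 | ethyl 2-methyl-3-oxobutanoate | CCOC(=O)C(C)C(C)=O | starting material
26 | ethyl 4-bromo-2-methyl-3-oxobutanoate | CCOC(=O)C(C)C(=O)CBr | intermediate (not isolated)
27 | 4-hydroxy-3-methylfuran-2(5H)-one | CC1=C(O)COC1=O | intermediate
28 | 4-methoxy-3-methylfuran-2(5H)-one | COC1=C(C)C(=O)OC1 | intermediate
29 | 5-{(2S,4E,6E)-9-[5-(furan-3-ylmethyl)furan-3-yl]-1-hydroxy-2,6-dimethylnona-4,6-dien-1-yl}-4-methoxy-3-methylfuran-2(5H)-one (mixture at C5 and C6) | COC1=C(C)C(=O)OC1C(O)[C@@H](C)C/C=C/C(C)=C/CCc1coc(Cc2ccoc2)c1 | intermediate
30 | methanesulfonate of 29 | COC1=C(C)C(=O)OC1C(OS(C)(=O)=O)[C@@H](C)C/C=C/C(C)=C/CCc1coc(Cc2ccoc2)c1 | intermediate (not isolated)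
31 | (5Z)-5-{(2S,4E,6E)-9-[5-(furan-3-ylmethyl)furan-3-yl]-2,6-dimethylnona-4,6-dien-1-ylidene}-4-methoxy-3-methylfuran-2(5H)-one | CC1=C(OC)/C(=C/[C@@H](C)C/C=C/C(C)=C/CCc2coc(Cc3ccoc3)c2)OC1=O | intermediate
32 | (5Z)-5-{(2S,4E,6E)-9-[5-(furan-3-ylmethyl)furan-3-yl]-2,6-dimethylnona-4,6-dien-1-ylidene}-4-hydroxy-3-methylfuran-2(5H)-one | CC1=C(O)/C(=C/[C@@H](C)C/C=C/C(C)=C/CCc2coc(Cc3ccoc3)c2)OC1=O | target

## Step count and risks

Total: 22 steps. Longest linear sequence: 13 steps from 1 (steps 1, 2, 3, 5, 6, 7, 8, 15, 16, 17, 20, 21, 22).

**Step 5 (key step).**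
- Most likely failure: loss of the fragile alkyl ketone ylide before productive attack, sequestration of the catalyst by the ylide or by released Me2S, or alkylation of the electron-rich furans (ring B, or the new ring A at C16) by the gold-activated alkyne.
- Fallback (sets out from 8 and 4, returns at 9): anti-Markovnikov hydration of 8 by hydroboration with dicyclohexylborane and buffered peroxide oxidation should give 5-[(tert-butyldimethylsilyl)oxy]pentanal F1. Condensation with pyrrolidine gives the enamine (E)-1-{5-[(tert-butyldimethylsilyl)oxy]pent-1-en-1-yl}pyrrolidine F2. Stork alkylation of F2 with bromo ketone 4 and buffered hydrolysis gives the 1,4-keto aldehyde 2-{3-[(tert-butyldimethylsilyl)oxy]propyl}-5-(furan-3-yl)-4-oxopentanal F3. Paal–Knorr cyclodehydration (pyridinium p-toluenesulfonate, toluene, warm) closes ring A to 9. The same C15–C18 and O–C16 bonds are formed, by alkylation and condensation, at the cost of mild acid contact for ring B and more steps.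

**Step 1.**
- Most likely failure: acid-induced opening or polymerisation of ring B during hydrobromination, or intramolecular alkylation of ring B by the protonated diazo ketone.
- Fallback (sets out from 1, returns at 5): coupling of 1 with MeNHOMe·HCl (carbonyldiimidazole) gives the Weinreb amide 2-(furan-3-yl)-N-methoxy-N-methylacetamide F4. Single addition of chloromethyllithium (from ICH2Cl and MeLi·LiBr, −78 °C) gives 1-chloro-3-(furan-3-yl)propan-2-one F5. Me2S with NaBr in acetone (halide exchange in the flask) then gives sulfonium bromide 5 without diazo compounds or strong acid.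

**Step 15.**
- Most likely failure: erosion of E selectivity at C9=C10, or γ-deprotonation or conjugate addition of the enal by the sulfonyl carbanion.
- Fallback (sets out from 13 and 17, returns at 22): Wittig methylenation of 13 (Ph3P=CH2) gives 2-(furan-3-ylmethyl)-4-[(3E)-4-methylhexa-3,5-dien-1-yl]furan F6. Olefin cross-metathesis of F6 with excess terminal alkene 17 (second-generation Grubbs catalyst, RuCl2(=CHPh)(PCy3)(H2IMes)) joins the two unhindered vinyl groups, the trisubstituted C11=C12 bond being too hindered to take part, and should give 22 with the thermodynamically preferred E geometry. This is shorter but less dependable in geometry, which is why it is held in reserve.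

**Step 20.**
- Most likely failure: epimerisation of C7 by enolisation of aldehyde 24 under the basic conditions, or retro-aldol on warming.
- Fallback (sets out from 28 and 24, returns at 29): silylation of 28 (TBSOTf, Et3N) gives the silyl dienol ether tert-butyl[(4-methoxy-3-methylfuran-2-yl)oxy]dimethylsilane F7. Vinylogous Mukaiyama aldol addition of F7 to 24 (BF3·OEt2, CH2Cl2, −78 °C) gives 29 after work-up with no base present.

**Step 22.**
- Most likely failure: reversible conjugate addition of thiolate to the ylidene lactone with Z/E scrambling, or incomplete demethylation.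
- Fallback (sets out from 27 and 24, returns at 32): Mitsunobu O-alkylation of 27 with 2-(trimethylsilyl)ethanol gives 3-methyl-4-[2-(trimethylsilyl)ethoxy]furan-2(5H)-one F8. Aldol addition to 24 as in step 20 gives 5-{(2S,4E,6E)-9-[5-(furan-3-ylmethyl)furan-3-yl]-1-hydroxy-2,6-dimethylnona-4,6-dien-1-yl}-3-methyl-4-[2-(trimethylsilyl)ethoxy]furan-2(5H)-one F9. Mesylation gives the methanesulfonate of F9 F10, and DBU elimination as in step 21 gives (5Z)-5-{(2S,4E,6E)-9-[5-(furan-3-ylmethyl)furan-3-yl]-2,6-dimethylnona-4,6-dien-1-ylidene}-3-methyl-4-[2-(trimethylsilyl)ethoxy]furan-2(5H)-one F11. Bu4NF then removes the silylethyl group by fluoride-induced fragmentation under neutral conditions to give 32.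

## Further compounds

F1 | step 5 | 5-[(tert-butyldimethylsilyl)oxy]pentanal | CC(C)(C)[Si](C)(C)OCCCCC=O
F2 | step 5 | (E)-1-{5-[(tert-butyldimethylsilyl)oxy]pent-1-en-1-yl}pyrrolidine | CC(C)(C)[Si](C)(C)OCCC/C=C/N1CCCC1
F3 | step 5 | 2-{3-[(tert-butyldimethylsilyl)oxy]propyl}-5-(furan-3-yl)-4-oxopentanal (racemic) | CC(C)(C)[Si](C)(C)OCCCC(C=O)CC(=O)Cc1ccoc1
F4 | step 1 | 2-(furan-3-yl)-N-methoxy-N-methylacetamide | CON(C)C(=O)Cc1ccoc1
F5 | step 1 | 1-chloro-3-(furan-3-yl)propan-2-one | ClCC(=O)Cc1ccoc1
F6 | step 15 | 2-(furan-3-ylmethyl)-4-[(3E)-4-methylhexa-3,5-dien-1-yl]furan | C=C/C(C)=C/CCc1coc(Cc2ccoc2)c1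
F7 | step 20 | tert-butyl[(4-methoxy-3-methylfuran-2-yl)oxy]dimethylsilane | COc1coc(O[Si](C)(C)C(C)(C)C)c1C
F8 | step 22 | 3-methyl-4-[2-(trimethylsilyl)ethoxy]furan-2(5H)-one | C[Si](C)(C)CCOC1=C(C)C(=O)OC1
F9 | step 22 | 5-{(2S,4E,6E)-9-[5-(furan-3-ylmethyl)furan-3-yl]-1-hydroxy-2,6-dimethylnona-4,6-dien-1-yl}-3-methyl-4-[2-(trimethylsilyl)ethoxy]furan-2(5H)-one | C[Si](C)(C)CCOC1=C(C)C(=O)OC1C(O)[C@@H](C)C/C=C/C(C)=C/CCc1coc(Cc2ccoc2)c1
F10 | step 22 | methanesulfonate of F9 | C[Si](C)(C)CCOC1=C(C)C(=O)OC1C(OS(C)(=O)=O)[C@@H](C)C/C=C/C(C)=C/CCc1coc(Cc2ccoc2)c1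
F11 | step 22 | (5Z)-5-{(2S,4E,6E)-9-[5-(furan-3-ylmethyl)furan-3-yl]-2,6-dimethylnona-4,6-dien-1-ylidene}-3-methyl-4-[2-(trimethylsilyl)ethoxy]furan-2(5H)-one | CC1=C(OCC[Si](C)(C)C)/C(=C/[C@@H](C)C/C=C/C(C)=C/CCc2coc(Cc3ccoc3)c2)OC1=O
A1 | alternative 1 | (3E,5E,8S)-9-[(tert-butyldimethylsilyl)oxy]-4,8-dimethylnona-3,5-dien-1-ol | CC(C)(C)[Si](C)(C)OC[C@@H](C)C/C=C/C(C)=C/CCO
A2 | alternative 1 | tert-butyl{[(2S,4E)-5-iodo-2-methylpent-4-en-1-yl]oxy}dimethylsilane | CC(C)(C)[Si](C)(C)OC[C@@H](C)C/C=C/I
A3 | alternative 1 | 2,3-dihydrofuran | C1=COCC1
A4 | alternative 2 | (5Z)-5-{(2S,4E,6E)-9-[5-(furan-3-ylmethyl)furan-3-yl]-2,6-dimethylnona-4,6-dien-1-ylidene}-4-methoxy-3-methylfuran-2(5H)-one (same structure as 31) | CC1=C(OC)/C(=C/[C@@H](C)C/C=C/C(C)=C/CCc2coc(Cc3ccoc3)c2)OC1=O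
A5 | alternative 2 | 4-{(2S,4E,6E)-9-[5-(furan-3-ylmethyl)furan-3-yl]-2,6-dimethylnona-4,6-dien-1-yl}-4-hydroxy-3-methoxy-2-methylcyclobut-2-en-1-one | COC1=C(C)C(=O)C1(O)C[C@@H](C)C/C=C/C(C)=C/CCc1coc(Cc2ccoc2)c1
A6 | alternative 2 | 3-methoxy-4-methylcyclobut-3-ene-1,2-dione | COC1=C(C)C(=O)C1=O
A7 | alternative 3 | 2-(furan-3-ylmethyl)-4-(pent-3-yn-1-yl)furan | CC#CCCc1coc(Cc2ccoc2)c1
A8 | alternative 3 | 3-ethynylfuran | C#Cc1ccoc1
A9 | alternative 3 | (Z)-2-(iodomethylidene)hept-5-yn-1-ol | OC/C(CCC#CC)=C\I
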